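**Plan**

Numbering (elemanolide): carbocycle C5–C10 (C10 quaternary, CH3 and vinyl C1=C2); C6–O lactone; C8–O ester; C5 carries C4(=C3H2)–C15H2OH; lactone C7–C11(=C13H2)–C12(=O)–O–C6; side chain C1′–C4′.
Retrosynthesis: cut the C8–O acyl bond (acid from an (R)-malate acetonide), the C11=C13 methylidene and the lactone C12–O6 bond, then the ring bond C5–C6, then C7–C8 (aldol), C8–C9 (one-carbon homologation) and C5–C10 (carbonyl tert-prenylation).
Enabling feature: O–C6–C5–C4(=C3H2) is a homoallylic alcohol built into the cyclohexane, so C5–C6 can arise by adding an allyl-metal C3–C4–C5 through C5 to a C6 aldehyde. Both carbons are electrophilic in the precursor (allylic benzoate, aldehyde) and are joined after palladium/zinc polarity reversal of the allyl unit.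
Forward: an acyclic C3–C12 chain is built linearly (C5–C10, then C8, then C7–C8), the carbocycle is closed last by the C5–C6 bond, then come the lactone, the exocyclic methylidene and the C8 ester.
Stereochemistry: C10 from the chiral iridium catalyst; C7 and C8 from an Evans auxiliary; C5 and C6 from the chair-like cyclisation transition state under control of C7, C8 and C10; C3′ from the chiral pool.

Key step: step 13

Assumption: the (S)-Tol-BINAP catalyst in step 2 is taken to give the (R)-configured quaternary carbon and the anti relationship drawn for 4; if the first batch shows the opposite sense, the (R)-ligand is used. The C5 configuration of 4–18 has no consequence, because C5 becomes part of an allyl-metal in step 13.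
Assumption: 27 is a catalogue compound derived from (R)-malic acid.

**Route**

Step 1
Reactants: 1 2-methylidenepropane-1,3-diol
Product: 2 2-{[(tert-butyldiphenylsilyl)oxy]methyl}prop-2-en-1-ol
Conditions: NaH (1.0 equiv), THF, 0 °C; TBDPSCl (1.0 equiv), 0 °C → rt
Reagents that add atoms: tert-butyl(chloro)diphenylsilane, CC(C)(C)[Si](Cl)(c1ccccc1)c1ccccc1
Why: Monosilylation of the symmetrical diol through its sparingly soluble monosodium alkoxide (O-silylation) should stop cleanly at the mono-ether; no stereocentre is formed.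

Step 2
Reactants: 2 2-{[(tert-butyldiphenylsilyl)oxy]methyl}prop-2-en-1-ol; 3 2-ethenyl-2-methyloxirane (racemic)
Product: 4 (2R,3R)-4-{[(tert-butyldiphenylsilyl)oxy]methyl}-2-ethenyl-2-methylpent-4-ene-1,3-diol
Conditions: (π-allyl)iridium C,O-benzoate complex from [Ir(cod)Cl]2, (S)-Tol-BINAP, 4-cyano-3-nitrobenzoic acid and allyl acetate (5 mol %), K3PO4 (5 mol %), 3 (3 equiv), THF, 45–60 °C
Reagents that add atoms: none
Why: Iridium-catalysed transfer-hydrogenative tert-(hydroxy)prenylation: the alcohol is dehydrogenated to the enal, which is attacked at its carbonyl carbon (C5) by the methyl-bearing terminus of the allyliridium alkoxide formed from the vinyl epoxide through a closed chair transition state, so the chiral ligand sets the quaternary C10 (and the anti C5 carbinol) stereoconvergently from racemic 3.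

Step 3
Reactants: 4 (2R,3R)-4-{[(tert-butyldiphenylsilyl)oxy]methyl}-2-ethenyl-2-methylpent-4-ene-1,3-diol
Product: 5 (3R,4R)-2-{[(tert-butyldiphenylsilyl)oxy]methyl}-4-ethenyl-4-methyl-5-[(triethylsilyl)oxy]pent-1-en-3-ol
Conditions: Et3SiCl (1.05 equiv), imidazole, CH2Cl2, −40 → 0 °C
Reagents that add atoms: chlorotriethylsilane, CC[Si](Cl)(CC)CC
Why: Selective O-silylation of the primary C9 hydroxyl over the secondary C5 hydroxyl, which is flanked by the quaternary carbon and the substituted alkene; no stereocentre is touched.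

Step 4
Reactants: 5 (3R,4R)-2-{[(tert-butyldiphenylsilyl)oxy]methyl}-4-ethenyl-4-methyl-5-[(triethylsilyl)oxy]pent-1-en-3-ol
Product: 6 (3R,4R)-2-{[(tert-butyldiphenylsilyl)oxy]methyl}-4-ethenyl-4-methyl-5-[(triethylsilyl)oxy]pent-1-en-3-yl benzoate
Conditions: BzCl (3 equiv), pyridine, DMAP (0.2 equiv), CH2Cl2, rt → 40 °C
Reagents that add atoms: benzoyl chloride, O=C(Cl)c1ccccc1
Why: DMAP-catalysed acylation turns the C5 hydroxyl into the allylic benzoate that protects it through the chain extension and later serves as the leaving group for ionisation; configuration is retained.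

Step 5
Reactants: 6 (3R,4R)-2-{[(tert-butyldiphenylsilyl)oxy]methyl}-4-ethenyl-4-methyl-5-[(triethylsilyl)oxy]pent-1-en-3-yl benzoate
Product: 7 (3R,4S)-2-{[(tert-butyldiphenylsilyl)oxy]methyl}-4-ethenyl-4-methyl-5-oxopent-1-en-3-yl benzoate
Conditions: (COCl)2, DMSO, CH2Cl2, −78 → −40 °C; Et3N, → 0 °C
Reagents that add atoms: none
Why: Swern oxidation with direct oxidative cleavage of the primary triethylsilyl ether (the chlorosulfonium ion attacks the silyl ether oxygen) should give the C9 aldehyde in one operation while the TBDPS ether and benzoate persist; the α-carbon is quaternary and cannot epimerise.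

Step 6
Reactants: 7 (3R,4S)-2-{[(tert-butyldiphenylsilyl)oxy]methyl}-4-ethenyl-4-methyl-5-oxopent-1-en-3-yl benzoate
Product: 8 (3S,4R)-2-{[(tert-butyldiphenylsilyl)oxy]methyl}-4-ethenyl-6-methoxy-4-methylhexa-1,5-dien-3-yl benzoate (E/Z mixture)
Conditions: MeOCH2PPh3Cl, KN(SiMe3)2, THF, 0 °C; then 7, −78 °C → rt
Reagents that add atoms: (methoxymethyl)triphenylphosphonium chloride, COC[P+](c1ccccc1)(c1ccccc1)c1ccccc1.[Cl-]
Why: Wittig methoxymethylenation of the non-enolisable neopentyl aldehyde adds the carbon that becomes C8; the enol ether geometry is irrelevant.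

Step 7
Reactants: 8 (3S,4R)-2-{[(tert-butyldiphenylsilyl)oxy]methyl}-4-ethenyl-6-methoxy-4-methylhexa-1,5-dien-3-yl benzoate
Product: 9 (3S,4S)-2-{[(tert-butyldiphenylsilyl)oxy]methyl}-4-ethenyl-4-methyl-6-oxohex-1-en-3-yl benzoate
Conditions: 2 M aq. HCl/THF (1:5), 0 °C → rt
Reagents that add atoms: water, O
Why: Acid hydrolysis of the enol ether liberates the homologated C8 aldehyde; the benzoate and the TBDPS ether tolerate dilute acid.

Step 8
Reactants: 10 4-tert-butoxy-4-oxobutanoic acid; 11 (4R)-4-benzyl-1,3-oxazolidin-2-one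
Product: 13 tert-butyl 4-[(4R)-4-benzyl-2-oxo-1,3-oxazolidin-3-yl]-4-oxobutanoate, via mixed pivalic anhydride 12 (not isolated)
Conditions: t-BuCOCl, Et3N, THF, −20 °C; then 11, LiCl, −20 °C → rt
Reagents that add atoms: none
Why: N-acylation of the oxazolidinone through the mixed pivalic anhydride; the auxiliary stereocentre is bought in.

Step 9
Reactants: 13 tert-butyl 4-[(4R)-4-benzyl-2-oxo-1,3-oxazolidin-3-yl]-4-oxobutanoate; 9 (3S,4S)-2-{[(tert-butyldiphenylsilyl)oxy]methyl}-4-ethenyl-4-methyl-6-oxohex-1-en-3-yl benzoate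
Product: 15 tert-butyl (3R,4S,6S,7S)-7-(benzoyloxy)-3-{[(4R)-4-benzyl-2-oxo-1,3-oxazolidin-3-yl]carbonyl}-8-{[(tert-butyldiphenylsilyl)oxy]methyl}-6-ethenyl-4-hydroxy-6-methylnon-8-enoate, via dibutylboron Z-enolate 14 (not isolated)
Conditions: Bu2BOTf, i-Pr2NEt, CH2Cl2, −78 → 0 °C; then 9, −78 → 0 °C; pH 7 buffer, MeOH, 30 % H2O2, 0 °C
Reagents that add atoms: none
Why: Evans syn-aldol: the Z-boron enolate reacts through a Zimmerman–Traxler chair whose face is dictated by the (R)-benzyl auxiliary, setting C7 (R) and C8 (S) independently of the remote C10.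

Step 10
Reactants: 15 tert-butyl (3R,4S,6S,7S)-7-(benzoyloxy)-3-{[(4R)-4-benzyl-2-oxo-1,3-oxazolidin-3-yl]carbonyl}-8-{[(tert-butyldiphenylsilyl)oxy]methyl}-6-ethenyl-4-hydroxy-6-methylnon-8-enoate
Product: 16 tert-butyl (3R,4S,6S,7S)-7-(benzoyloxy)-3-{[(4R)-4-benzyl-2-oxo-1,3-oxazolidin-3-yl]carbonyl}-4-[(tert-butyldimethylsilyl)oxy]-8-{[(tert-butyldiphenylsilyl)oxy]methyl}-6-ethenyl-6-methylnon-8-enoate
Conditions: TBSOTf, 2,6-lutidine, CH2Cl2, −78 → 0 °C
Reagents that add atoms: tert-butyldimethylsilyl trifluoromethanesulfonate, CC(C)(C)[Si](C)(C)OS(=O)(=O)C(F)(F)F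
Why: O-silylation of the aldol hydroxyl blocks O8, so that later only O6 can close the lactone; low temperature spares the tert-butyl ester.

Step 11
Reactants: 16 tert-butyl (3R,4S,6S,7S)-7-(benzoyloxy)-3-{[(4R)-4-benzyl-2-oxo-1,3-oxazolidin-3-yl]carbonyl}-4-[(tert-butyldimethylsilyl)oxy]-8-{[(tert-butyldiphenylsilyl)oxy]methyl}-6-ethenyl-6-methylnon-8-enoate
Product: 17 tert-butyl (3S,4S,6S,7S)-7-(benzoyloxy)-4-[(tert-butyldimethylsilyl)oxy]-8-{[(tert-butyldiphenylsilyl)oxy]methyl}-6-ethenyl-3-(hydroxymethyl)-6-methylnon-8-enoate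
Conditions: NaBH4, THF/H2O (4:1), 0 °C → rt
Reagents that add atoms: none
Why: Reductive removal of the auxiliary: borohydride reduces the activated exocyclic imide carbonyl much faster than the tert-butyl ester or the hindered benzoate, giving the C6 primary alcohol without touching C7.

Step 12
Reactants: 17 tert-butyl (3S,4S,6S,7S)-7-(benzoyloxy)-4-[(tert-butyldimethylsilyl)oxy]-8-{[(tert-butyldiphenylsilyl)oxy]methyl}-6-ethenyl-3-(hydroxymethyl)-6-methylnon-8-enoate
Product: 18 tert-butyl (3R,4S,6S,7S)-7-(benzoyloxy)-4-[(tert-butyldimethylsilyl)oxy]-8-{[(tert-butyldiphenylsilyl)oxy]methyl}-6-ethenyl-3-formyl-6-methylnon-8-enoate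
Conditions: Dess–Martin periodinane, CH2Cl2, 0 °C → rt
Reagents that add atoms: none
Why: Dess–Martin oxidation gives the C6 aldehyde under non-basic conditions, so the α-stereocentre C7 and the β-silyloxy group are preserved.

Step 13
Reactants: 18 tert-butyl (3R,4S,6S,7S)-7-(benzoyloxy)-4-[(tert-butyldimethylsilyl)oxy]-8-{[(tert-butyldiphenylsilyl)oxy]methyl}-6-ethenyl-3-formyl-6-methylnon-8-enoate
Product: 20 tert-butyl 2-[(1S,2R,3R,4S,6S)-6-[(tert-butyldimethylsilyl)oxy]-3-(3-{[tert-butyldiphenylsilyl]oxy}prop-1-en-2-yl)-4-ethenyl-2-hydroxy-4-methylcyclohexyl]acetate, via ethylzinc allyl species 19 (not isolated)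
Conditions: Pd(PPh3)4 (10 mol %), Et2Zn (3 equiv), THF (0.01 M), 0 °C → rt; aq. NH4Cl
Reagents that add atoms: none
Why: Zerovalent palladium ionises the secondary allylic benzoate at C5 to a π-allylpalladium benzoate spanning C3–C4–C5, Et2Zn transmetalates it to the nucleophilic allylzinc 19 (the ethyl group leaves palladium as ethene and the catalyst is regenerated), and 19 adds through its γ-carbon C5 to the aldehyde carbon C6, so two carbons that were both electrophilic are joined after polarity reversal of the allyl unit. The closest known reaction type is the palladium-catalysed, Et2Zn-promoted umpolung allylation of aldehydes with allylic benzoates, a catalytic relative of the Barbier and Nozaki–Hiyama allylations, run here intramolecularly at high dilution. The six-membered carbocycle C5–C6–C7–C8–C9–C10 closes by 6-exo-trig attack on the carbonyl group with only the γ-carbon of the allyl unit entering the ring, which leaves the C4=C3 methylidene and the C15 silyloxymethyl group on the exocyclic C4. C5 and C6 are set together in a chair-like ring-forming transition state fused trans to the six-membered Zn–O=C6–C5–C4–C3 array: the C7 CH2CO2t-Bu and C8 OTBS groups sit equatorial, C10 is thereby forced to carry its methyl axial and its vinyl equatorial, and the forming C6–O and C5–C4 bonds both take equatorial positions, giving the 5,6-trans-6,7-trans product. The step needs γ- rather than α-attack (six- versus eight-membered ring), which the tether enforces, and addition to the aldehyde in the presence of the tert-butyl ester and silyl ethers, which the mild organozinc secures. Fast 1,3-metallotropic equilibration of the allylzinc makes the C5 configuration of 18 and the alkene geometry of 19 irrelevant.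

Step 14
Reactants: 20 tert-butyl 2-[(1S,2R,3R,4S,6S)-6-[(tert-butyldimethylsilyl)oxy]-3-(3-{[tert-butyldiphenylsilyl]oxy}prop-1-en-2-yl)-4-ethenyl-2-hydroxy-4-methylcyclohexyl]acetate
Product: 21 (3aS,4S,6S,7R,7aR)-4-[(tert-butyldimethylsilyl)oxy]-7-(3-{[tert-butyldiphenylsilyl]oxy}prop-1-en-2-yl)-6-ethenyl-6-methylhexahydro-1-benzofuran-2(3H)-one
Conditions: camphorsulfonic acid (0.2 equiv), toluene, 60 °C
Reagents that add atoms: none
Why: Acid-catalysed lactonisation (intramolecular transesterification) of the γ-hydroxy tert-butyl ester closes the trans-fused 6,12-lactone; O8 is silylated, so no 8,12-lactone can form, and any lactone already formed in step 13 converges here.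

Step 15
Reactants: 21 (3aS,4S,6S,7R,7aR)-4-[(tert-butyldimethylsilyl)oxy]-7-(3-{[tert-butyldiphenylsilyl]oxy}prop-1-en-2-yl)-6-ethenyl-6-methylhexahydro-1-benzofuran-2(3H)-one
Product: 25 (3aS,4S,6S,7R,7aR)-4-[(tert-butyldimethylsilyl)oxy]-7-(3-{[tert-butyldiphenylsilyl]oxy}prop-1-en-2-yl)-6-ethenyl-6-methyl-3-methylidenehexahydro-1-benzofuran-2(3H)-one, via lithium enolate 22 (not isolated), via Mannich base 23 (not isolated), via trimethylammonium iodide 24 (not isolated)
Conditions: LiN(i-Pr)2, THF, −78 °C; CH2=NMe2+ I−, −78 °C → rt; MeI, THF/MeOH, rt; sat. aq. NaHCO3, CH2Cl2, rt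
Reagents that add atoms: N,N-dimethylmethylideneammonium iodide (Eschenmoser's salt), C=[N+](C)C.[I-]
Why: α-Methylenation of the lactone by Mannich reaction of its enolate with Eschenmoser's salt, N-methylation and base-induced β-elimination of trimethylamine; the transient C11 stereocentre disappears and no other position is enolisable.

Step 16
Reactants: 25 (3aS,4S,6S,7R,7aR)-4-[(tert-butyldimethylsilyl)oxy]-7-(3-{[tert-butyldiphenylsilyl]oxy}prop-1-en-2-yl)-6-ethenyl-6-methyl-3-methylidenehexahydro-1-benzofuran-2(3H)-one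
Product: 26 (3aR,4S,6S,7R,7aR)-7-(3-{[tert-butyldiphenylsilyl]oxy}prop-1-en-2-yl)-6-ethenyl-4-hydroxy-6-methyl-3-methylidenehexahydro-1-benzofuran-2(3H)-one
Conditions: 48 % aq. HF, MeCN, 0 °C → rt (monitored)
Reagents that add atoms: none
Why: Acidic fluoride cleaves the tert-butyldimethylsilyl ether much faster than the tert-butyldiphenylsilyl ether (chemoselective desilylation), freeing only O8 under conditions too acidic for lactone migration.

Step 17
Reactants: 27 methyl 2-[(4R)-2,2-dimethyl-1,3-dioxolan-4-yl]acetate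
Product: 31 methyl 2-[(4R)-2,2-dimethyl-1,3-dioxolan-4-yl]prop-2-enoate, via lithium enolate 28 (not isolated), via Mannich base 29 (not isolated), via trimethylammonium iodide 30 (not isolated)
Conditions: LiN(i-Pr)2, THF, −78 °C; CH2=NMe2+ I− (powdered), −78 °C; MeI, −78 °C → rt; sat. aq. NaHCO3, CH2Cl2, rt
Reagents that add atoms: N,N-dimethylmethylideneammonium iodide (Eschenmoser's salt), C=[N+](C)C.[I-]
Why: The same Mannich/quaternisation/elimination α-methylenation on the ester enolate, trapped at −78 °C before the β-alkoxy group can leave; the C3′ stereocentre is not part of the enolate and is retained.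

Step 18
Reactants: 31 methyl 2-[(4R)-2,2-dimethyl-1,3-dioxolan-4-yl]prop-2-enoate
Product: 32 2-[(4R)-2,2-dimethyl-1,3-dioxolan-4-yl]prop-2-enoic acid
Conditions: LiOH·H2O, THF/H2O (3:1), 0 °C → rt; 1 M HCl to pH 3, 0 °C
Reagents that add atoms: lithium hydroxide, [Li+].[OH-]
Why: Saponification of the methyl ester (acyl–oxygen cleavage), with brief cold acidification so that the acetonide survives.

Step 19
Reactants: 26 (3aR,4S,6S,7R,7aR)-7-(3-{[tert-butyldiphenylsilyl]oxy}prop-1-en-2-yl)-6-ethenyl-4-hydroxy-6-methyl-3-methylidenehexahydro-1-benzofuran-2(3H)-one; 32 2-[(4R)-2,2-dimethyl-1,3-dioxolan-4-yl]prop-2-enoic acid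
Product: 34 (3aR,4S,6S,7R,7aR)-7-(3-{[tert-butyldiphenylsilyl]oxy}prop-1-en-2-yl)-6-ethenyl-6-methyl-3-methylidene-2-oxooctahydro-1-benzofuran-4-yl 2-[(4R)-2,2-dimethyl-1,3-dioxolan-4-yl]prop-2-enoate, via Yamaguchi mixed anhydride 33 (not isolated)
Conditions: 2,4,6-trichlorobenzoyl chloride, Et3N, toluene, rt; then 26, DMAP, toluene, rt
Reagents that add atoms: none
Why: Yamaguchi esterification acylates the equatorial C8 hydroxyl, the only free hydroxyl, with retention at C8 and without touching C3′.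

Step 20
Reactants: 34 (3aR,4S,6S,7R,7aR)-7-(3-{[tert-butyldiphenylsilyl]oxy}prop-1-en-2-yl)-6-ethenyl-6-methyl-3-methylidene-2-oxooctahydro-1-benzofuran-4-yl 2-[(4R)-2,2-dimethyl-1,3-dioxolan-4-yl]prop-2-enoate
Product: 35 (3aR,4S,6S,7R,7aR)-6-ethenyl-7-(3-hydroxyprop-1-en-2-yl)-6-methyl-3-methylidene-2-oxooctahydro-1-benzofuran-4-yl 2-[(4R)-2,2-dimethyl-1,3-dioxolan-4-yl]prop-2-enoate
Conditions: HF·pyridine, pyridine/THF, 0 °C → rt
Reagents that add atoms: none
Why: Fluoride-mediated cleavage of the primary allylic silyl ether under buffered, non-basic conditions, which avoids conjugate addition and acyl migration.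

Step 21
Reactants: 35 (3aR,4S,6S,7R,7aR)-6-ethenyl-7-(3-hydroxyprop-1-en-2-yl)-6-methyl-3-methylidene-2-oxooctahydro-1-benzofuran-4-yl 2-[(4R)-2,2-dimethyl-1,3-dioxolan-4-yl]prop-2-enoate
Product: 36 (3aR,4S,6S,7R,7aR)-6-ethenyl-7-(3-hydroxyprop-1-en-2-yl)-6-methyl-3-methylidene-2-oxooctahydro-1-benzofuran-4-yl (3R)-3,4-dihydroxy-2-methylidenebutanoate (target)
Conditions: AcOH/H2O/THF (3:1:1), rt → 35 °C
Reagents that add atoms: none
Why: Mild acid hydrolysis of the terminal acetonide releases the 3′,4′-diol; base is avoided so that the γ-hydroxy ester does not lactonise and no stereocentre is affected.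

**Compound list**

1 | 2-methylidenepropane-1,3-diol | C=C(CO)CO | starting material
2 | 2-{[(tert-butyldiphenylsilyl)oxy]methyl}prop-2-en-1-ol | C=C(CO)CO[Si](c1ccccc1)(c1ccccc1)C(C)(C)C | intermediate
3 | 2-ethenyl-2-methyloxirane (isoprene monoxide, racemic) | C=CC1(C)CO1 | starting material
4 | (2R,3R)-4-{[(tert-butyldiphenylsilyl)oxy]methyl}-2-ethenyl-2-methylpent-4-ene-1,3-diol | C=C[C@](C)(CO)[C@H](O)C(=C)CO[Si](c1ccccc1)(c1ccccc1)C(C)(C)C | intermediate
5 | (3R,4R)-2-{[(tert-butyldiphenylsilyl)oxy]methyl}-4-ethenyl-4-methyl-5-[(triethylsilyl)oxy]pent-1-en-3-ol | C=C[C@](C)(CO[Si](CC)(CC)CC)[C@H](O)C(=C)CO[Si](c1ccccc1)(c1ccccc1)C(C)(C)C | intermediate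
6 | (3R,4R)-2-{[(tert-butyldiphenylsilyl)oxy]methyl}-4-ethenyl-4-methyl-5-[(triethylsilyl)oxy]pent-1-en-3-yl benzoate | C=C[C@](C)(CO[Si](CC)(CC)CC)[C@H](OC(=O)c1ccccc1)C(=C)CO[Si](c1ccccc1)(c1ccccc1)C(C)(C)C | intermediate
7 | (3R,4S)-2-{[(tert-butyldiphenylsilyl)oxy]methyl}-4-ethenyl-4-methyl-5-oxopent-1-en-3-yl benzoate | C=C[C@](C)(C=O)[C@H](OC(=O)c1ccccc1)C(=C)CO[Si](c1ccccc1)(c1ccccc1)C(C)(C)C | intermediate
8 | (3S,4R)-2-{[(tert-butyldiphenylsilyl)oxy]methyl}-4-ethenyl-6-methoxy-4-methylhexa-1,5-dien-3-yl benzoate (E/Z mixture at the enol ether) | C=C[C@](C)(C=COC)[C@H](OC(=O)c1ccccc1)C(=C)CO[Si](c1ccccc1)(c1ccccc1)C(C)(C)C | intermediate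
9 | (3S,4S)-2-{[(tert-butyldiphenylsilyl)oxy]methyl}-4-ethenyl-4-methyl-6-oxohex-1-en-3-yl benzoate | C=C[C@](C)(CC=O)[C@H](OC(=O)c1ccccc1)C(=C)CO[Si](c1ccccc1)(c1ccccc1)C(C)(C)C | intermediate
10 | 4-tert-butoxy-4-oxobutanoic acid | CC(C)(C)OC(=O)CCC(=O)O | starting material
11 | (4R)-4-benzyl-1,3-oxazolidin-2-one | O=C1N[C@H](Cc2ccccc2)CO1 | starting material
12 | 4-tert-butoxy-4-oxobutanoic pivalic anhydride | CC(C)(C)OC(=O)CCC(=O)OC(=O)C(C)(C)C | intermediate (not isolated)
13 | tert-butyl 4-[(4R)-4-benzyl-2-oxo-1,3-oxazolidin-3-yl]-4-oxobutanoate | CC(C)(C)OC(=O)CCC(=O)N1[C@H](Cc2ccccc2)COC1=O | intermediate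
14 | dibutylboron (Z)-enolate of 13 | CCCCB(CCCC)O/C(=C\CC(=O)OC(C)(C)C)N1[C@H](Cc2ccccc2)COC1=O | intermediate (not isolated)
15 | tert-butyl (3R,4S,6S,7S)-7-(benzoyloxy)-3-{[(4R)-4-benzyl-2-oxo-1,3-oxazolidin-3-yl]carbonyl}-8-{[(tert-butyldiphenylsilyl)oxy]methyl}-6-ethenyl-4-hydroxy-6-methylnon-8-enoate | CC(C)(C)OC(=O)C[C@H]([C@@H](O)C[C@@](C)(C=C)[C@H](OC(=O)c1ccccc1)C(=C)CO[Si](c1ccccc1)(c1ccccc1)C(C)(C)C)C(=O)N1[C@H](Cc2ccccc2)COC1=O | intermediate
16 | 4-O-tert-butyldimethylsilyl ether of 15 (3R,4S,6S,7S) | CC(C)(C)OC(=O)C[C@H]([C@@H](O[Si](C)(C)C(C)(C)C)C[C@@](C)(C=C)[C@H](OC(=O)c1ccccc1)C(=C)CO[Si](c1ccccc1)(c1ccccc1)C(C)(C)C)C(=O)N1[C@H](Cc2ccccc2)COC1=O | intermediate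
17 | tert-butyl (3S,4S,6S,7S)-7-(benzoyloxy)-4-[(tert-butyldimethylsilyl)oxy]-8-{[(tert-butyldiphenylsilyl)oxy]methyl}-6-ethenyl-3-(hydroxymethyl)-6-methylnon-8-enoate | CC(C)(C)OC(=O)C[C@@H](CO)[C@@H](O[Si](C)(C)C(C)(C)C)C[C@@](C)(C=C)[C@H](OC(=O)c1ccccc1)C(=C)CO[Si](c1ccccc1)(c1ccccc1)C(C)(C)C | intermediate
18 | tert-butyl (3R,4S,6S,7S)-7-(benzoyloxy)-4-[(tert-butyldimethylsilyl)oxy]-8-{[(tert-butyldiphenylsilyl)oxy]methyl}-6-ethenyl-3-formyl-6-methylnon-8-enoate | CC(C)(C)OC(=O)C[C@@H](C=O)[C@@H](O[Si](C)(C)C(C)(C)C)C[C@@](C)(C=C)[C@H](OC(=O)c1ccccc1)C(=C)CO[Si](c1ccccc1)(c1ccccc1)C(C)(C)C | intermediate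
19 | ethylzinc allyl species from 18 (zinc on C3, alkene geometry mobile) | CC[Zn]CC(CO[Si](c1ccccc1)(c1ccccc1)C(C)(C)C)=C[C@](C)(C=C)C[C@H](O[Si](C)(C)C(C)(C)C)[C@H](C=O)CC(=O)OC(C)(C)C | intermediate (not isolated)
20 | tert-butyl 2-[(1S,2R,3R,4S,6S)-6-[(tert-butyldimethylsilyl)oxy]-3-(3-{[tert-butyldiphenylsilyl]oxy}prop-1-en-2-yl)-4-ethenyl-2-hydroxy-4-methylcyclohexyl]acetate | C=C[C@]1(C)C[C@H](O[Si](C)(C)C(C)(C)C)[C@@H](CC(=O)OC(C)(C)C)[C@H](O)[C@H]1C(=C)CO[Si](c1ccccc1)(c1ccccc1)C(C)(C)C | intermediate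
21 | (3aS,4S,6S,7R,7aR)-4-[(tert-butyldimethylsilyl)oxy]-7-(3-{[tert-butyldiphenylsilyl]oxy}prop-1-en-2-yl)-6-ethenyl-6-methylhexahydro-1-benzofuran-2(3H)-one | C=C[C@]1(C)C[C@H](O[Si](C)(C)C(C)(C)C)[C@H]2CC(=O)O[C@@H]2[C@H]1C(=C)CO[Si](c1ccccc1)(c1ccccc1)C(C)(C)C | intermediate
22 | lithium enolate of 21 | C=C[C@]1(C)C[C@H](O[Si](C)(C)C(C)(C)C)[C@H]2C=C(O[Li])O[C@@H]2[C@H]1C(=C)CO[Si](c1ccccc1)(c1ccccc1)C(C)(C)C | intermediate (not isolated)
23 | 3-[(dimethylamino)methyl] derivative of 21 (either C11 epimer) | C=C[C@]1(C)C[C@H](O[Si](C)(C)C(C)(C)C)[C@H]2C(CN(C)C)C(=O)O[C@@H]2[C@H]1C(=C)CO[Si](c1ccccc1)(c1ccccc1)C(C)(C)C | intermediate (not isolated)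
24 | 3-[(trimethylammonio)methyl] derivative of 21, iodide | C=C[C@]1(C)C[C@H](O[Si](C)(C)C(C)(C)C)[C@H]2C(C[N+](C)(C)C)C(=O)O[C@@H]2[C@H]1C(=C)CO[Si](c1ccccc1)(c1ccccc1)C(C)(C)C.[I-] | intermediate (not isolated)
25 | (3aS,4S,6S,7R,7aR)-4-[(tert-butyldimethylsilyl)oxy]-7-(3-{[tert-butyldiphenylsilyl]oxy}prop-1-en-2-yl)-6-ethenyl-6-methyl-3-methylidenehexahydro-1-benzofuran-2(3H)-one | C=C[C@]1(C)C[C@H](O[Si](C)(C)C(C)(C)C)[C@H]2C(=C)C(=O)O[C@@H]2[C@H]1C(=C)CO[Si](c1ccccc1)(c1ccccc1)C(C)(C)C | intermediate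
26 | (3aR,4S,6S,7R,7aR)-7-(3-{[tert-butyldiphenylsilyl]oxy}prop-1-en-2-yl)-6-ethenyl-4-hydroxy-6-methyl-3-methylidenehexahydro-1-benzofuran-2(3H)-one | C=C[C@]1(C)C[C@H](O)[C@H]2C(=C)C(=O)O[C@@H]2[C@H]1C(=C)CO[Si](c1ccccc1)(c1ccccc1)C(C)(C)C | intermediate
27 | methyl 2-[(4R)-2,2-dimethyl-1,3-dioxolan-4-yl]acetate | COC(=O)C[C@@H]1COC(C)(C)O1 | starting material
28 | lithium enolate of 27 | COC(O[Li])=C[C@@H]1COC(C)(C)O1 | intermediate (not isolated)
29 | methyl 3-(dimethylamino)-2-[(4R)-2,2-dimethyl-1,3-dioxolan-4-yl]propanoate (either C2 epimer) | COC(=O)C(CN(C)C)[C@@H]1COC(C)(C)O1 | intermediate (not isolated)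
30 | N-methyl quaternary ammonium iodide of 29 | COC(=O)C(C[N+](C)(C)C)[C@@H]1COC(C)(C)O1.[I-] | intermediate (not isolated)
31 | methyl 2-[(4R)-2,2-dimethyl-1,3-dioxolan-4-yl]prop-2-enoate | COC(=O)C(=C)[C@@H]1COC(C)(C)O1 | intermediate
32 | 2-[(4R)-2,2-dimethyl-1,3-dioxolan-4-yl]prop-2-enoic acid | C=C([C@@H]1COC(C)(C)O1)C(=O)O | intermediate
33 | 2-[(4R)-2,2-dimethyl-1,3-dioxolan-4-yl]prop-2-enoic 2,4,6-trichlorobenzoic anhydride | C=C([C@@H]1COC(C)(C)O1)C(=O)OC(=O)c1c(Cl)cc(Cl)cc1Cl | intermediate (not isolated)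
34 | (3aR,4S,6S,7R,7aR)-7-(3-{[tert-butyldiphenylsilyl]oxy}prop-1-en-2-yl)-6-ethenyl-6-methyl-3-methylidene-2-oxooctahydro-1-benzofuran-4-yl 2-[(4R)-2,2-dimethyl-1,3-dioxolan-4-yl]prop-2-enoate | C=C[C@]1(C)C[C@H](OC(=O)C(=C)[C@@H]3COC(C)(C)O3)[C@H]2C(=C)C(=O)O[C@@H]2[C@H]1C(=C)CO[Si](c1ccccc1)(c1ccccc1)C(C)(C)C | intermediate
35 | (3aR,4S,6S,7R,7aR)-6-ethenyl-7-(3-hydroxyprop-1-en-2-yl)-6-methyl-3-methylidene-2-oxooctahydro-1-benzofuran-4-yl 2-[(4R)-2,2-dimethyl-1,3-dioxolan-4-yl]prop-2-enoate | C=C[C@]1(C)C[C@H](OC(=O)C(=C)[C@@H]3COC(C)(C)O3)[C@H]2C(=C)C(=O)O[C@@H]2[C@H]1C(=C)CO | intermediate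
36 | (3aR,4S,6S,7R,7aR)-6-ethenyl-7-(3-hydroxyprop-1-en-2-yl)-6-methyl-3-methylidene-2-oxooctahydro-1-benzofuran-4-yl (3R)-3,4-dihydroxy-2-methylidenebutanoate | C=C[C@]1(C)C[C@H](OC(=O)C(=C)[C@@H](O)CO)[C@H]2C(=C)C(=O)O[C@@H]2[C@H]1C(=C)CO | target

**Step count and risks**

Total steps: 21. Longest linear sequence: 18 steps (steps 1–7, 9–16, 19–21).

Steps most likely to fail:

1. Step 13 (ring closure). What may go wrong: slow ionisation of the hindered secondary allylic benzoate, protonolysis or hydride reduction of the allyl-metal before it cyclises, ethyl transfer from zinc to the aldehyde, or erosion of the trans selectivity. The fallback replaces the in-situ polarity reversal by an isolated allylsilane and a Lewis-acid-promoted Hosomi–Sakurai cyclisation. It sets out from alcohol 17: palladium-catalysed silylation of the allylic benzoate with Me3SiSiMe3 (Pd2(dba)3, LiCl, DMF) puts silicon on the unhindered terminus C3 and gives tert-butyl 4-[(tert-butyldimethylsilyl)oxy]-8-{[(tert-butyldiphenylsilyl)oxy]methyl}-6-ethenyl-3-(hydroxymethyl)-6-methyl-9-(trimethylsilyl)non-7-enoate F1. Dess–Martin oxidation gives the corresponding 3-formyl allylsilane F2. BF3·OEt2 in CH2Cl2 at −78 °C then closes C5–C6 through an open transition state with the same all-equatorial chair preference, and the route is rejoined at cyclohexanol 20.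

2. Step 2 (quaternary carbon). What may go wrong: conjugate reduction or isomerisation of the transient 2-substituted acrolein under the transfer-hydrogenation conditions, or insufficient anti and enantiofacial control, which would lower the optical purity of C10. The fallback builds C10 by auxiliary-controlled aldol reaction and chelate-controlled alkylation, and sets out from allylic alcohol 2. MnO2 oxidation gives 2-{[(tert-butyldiphenylsilyl)oxy]methyl}prop-2-enal F3. An Evans syn-aldol with commercial (4S)-4-benzyl-3-[(E)-but-2-enoyl]-1,3-oxazolidin-2-one (Bu2BOTf, Et3N; α-attack of the boron dienolate) gives (4S)-4-benzyl-3-[(2S,3S)-4-{[(tert-butyldiphenylsilyl)oxy]methyl}-2-ethenyl-3-hydroxypent-4-enoyl]-1,3-oxazolidin-2-one F4, which fixes C5. Transesterification with MeOMgBr gives methyl (2S,3S)-4-{[(tert-butyldiphenylsilyl)oxy]methyl}-2-ethenyl-3-hydroxypent-4-enoate F5. Fráter–Seebach methylation of its dianion (LiN(i-Pr)2, 2.2 equiv, then MeI) places the methyl group anti to the alkoxide and gives methyl (2S,3R)-4-{[(tert-butyldiphenylsilyl)oxy]methyl}-2-ethenyl-3-hydroxy-2-methylpent-4-enoate F6. LiBH4 reduction of the ester returns to diol 4.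

3. Step 17 (side-chain methylenation). What may go wrong: β-elimination of the acetonide oxygen from the ester enolate before the poorly soluble iminium salt traps it. The fallback runs the methylenation on an alkoxide–enolate dianion, whose β-oxygen is an alkoxide and cannot leave, and sets out from ester 27. Acid-catalysed acetonide cleavage with spontaneous lactonisation (TsOH, MeOH/H2O) gives (4R)-4-hydroxydihydrofuran-2(3H)-one F7. Its dianion (LiN(i-Pr)2, 2.2 equiv) is methylenated by the same Mannich/quaternisation/elimination sequence to (4R)-4-hydroxy-3-methylidenedihydrofuran-2(3H)-one F8. Ring-opening acetalisation (2,2-dimethoxypropane, MeOH, TsOH) returns to acrylate 31.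

Further compounds
F1 | step 13 | tert-butyl 4-[(tert-butyldimethylsilyl)oxy]-8-{[(tert-butyldiphenylsilyl)oxy]methyl}-6-ethenyl-3-(hydroxymethyl)-6-methyl-9-(trimethylsilyl)non-7-enoate (C3, C4, C6 as in 17; E/Z mixture) | C[Si](C)(C)CC(CO[Si](c1ccccc1)(c1ccccc1)C(C)(C)C)=C[C@](C)(C=C)C[C@H](O[Si](C)(C)C(C)(C)C)[C@H](CO)CC(=O)OC(C)(C)C
F2 | step 13 | tert-butyl 4-[(tert-butyldimethylsilyl)oxy]-8-{[(tert-butyldiphenylsilyl)oxy]methyl}-6-ethenyl-3-formyl-6-methyl-9-(trimethylsilyl)non-7-enoate (C3, C4, C6 as in 18; E/Z mixture) | C[Si](C)(C)CC(CO[Si](c1ccccc1)(c1ccccc1)C(C)(C)C)=C[C@](C)(C=C)C[C@H](O[Si](C)(C)C(C)(C)C)[C@H](C=O)CC(=O)OC(C)(C)C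
F3 | step 2 | 2-{[(tert-butyldiphenylsilyl)oxy]methyl}prop-2-enal | O=CC(=C)CO[Si](c1ccccc1)(c1ccccc1)C(C)(C)C
F4 | step 2 | (4S)-4-benzyl-3-[(2S,3S)-4-{[(tert-butyldiphenylsilyl)oxy]methyl}-2-ethenyl-3-hydroxypent-4-enoyl]-1,3-oxazolidin-2-one | C=C[C@@H]([C@H](O)C(=C)CO[Si](c1ccccc1)(c1ccccc1)C(C)(C)C)C(=O)N1[C@@H](Cc2ccccc2)COC1=O
F5 | step 2 | methyl (2S,3S)-4-{[(tert-butyldiphenylsilyl)oxy]methyl}-2-ethenyl-3-hydroxypent-4-enoate | COC(=O)[C@@H](C=C)[C@H](O)C(=C)CO[Si](c1ccccc1)(c1ccccc1)C(C)(C)C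
F6 | step 2 | methyl (2S,3R)-4-{[(tert-butyldiphenylsilyl)oxy]methyl}-2-ethenyl-3-hydroxy-2-methylpent-4-enoate | COC(=O)[C@@](C)(C=C)[C@H](O)C(=C)CO[Si](c1ccccc1)(c1ccccc1)C(C)(C)C
F7 | step 17 | (4R)-4-hydroxydihydrofuran-2(3H)-one | O=C1C[C@@H](O)CO1
F8 | step 17 | (4R)-4-hydroxy-3-methylidenedihydrofuran-2(3H)-one | C=C1[C@@H](O)COC1=O
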